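The seven-membered ring is opened between C5 and C6 (azulene numbering: C3 isopropyl, C3a ring-fusion carbinol, C6 methyl carbinol, C7 ester carbon, C8a angular methyl). Because C6 carries a methyl group and adjoins the oxygenated C7, this bond can be forged as the alkene of an α-methyl enone (C5=C6–C7=O): ring-closing metathesis joins an allyl group on C3a to an isopropenyl ketone arm on C8a, both cis on a cyclopentane. That cyclopentane is carved from (S)-limonene by ring contraction, Claisen rearrangement and allylation. The enone then relays the C7 and C6 stereocentres by reduction and radical hydration.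

Key step: step 9

Remark: the SMILES is read as placing the C3 isopropyl, C3a hydroxyl, C8a methyl and C7 acyloxy groups on one face of the cis-fused bicycle and the C6 hydroxyl on the other; the route is built for this relative and absolute configuration.

Step 1
Reactants: 1 (S)-(−)-limonene
Product: 2 (4S)-1-methyl-4-(propan-2-yl)cyclohex-1-ene
Conditions: H2 (1 atm), RhCl(PPh3)3 (1 mol %), toluene/EtOH, rt
Reagents that add atoms: none
Why: Chemoselective homogeneous hydrogenation: RhCl(PPh3)3 saturates the 1,1-disubstituted isopropenyl alkene far faster than the trisubstituted ring alkene and leaves the C4 stereocentre untouched.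

Step 2
Reactants: 2 (4S)-1-methyl-4-(propan-2-yl)cyclohex-1-ene
Product: 4 (3S)-6-oxo-3-(propan-2-yl)heptanal, via ozonide 3 (not isolated)
Conditions: O3, CH2Cl2, −78 °C; then Me2S, −78 °C to rt
Reagents that add atoms: ozone, [O-][O+]=O
Why: Ozonolysis with reductive work-up cleaves the single remaining alkene to the 1,6-keto aldehyde, and the stereocentre, β to the aldehyde, cannot enolise.

Step 3
Reactants: 4 (3S)-6-oxo-3-(propan-2-yl)heptanal
Product: 6 (5R)-2-methyl-5-(propan-2-yl)cyclopent-1-ene-1-carbaldehyde, via aldol adduct 5 (not isolated)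
Conditions: piperidine (0.2 equiv), AcOH (0.2 equiv), toluene, 80 °C
Reagents that add atoms: none
Why: Intramolecular enamine-mediated aldol condensation: the piperidine enamine of the aldehyde attacks the methyl ketone (five-membered ring closure) and the aldol dehydrates to the tetrasubstituted enal, while the isopropyl-bearing carbon is not acidic in any intermediate and keeps its configuration.

Step 4
Reactants: 6 (5R)-2-methyl-5-(propan-2-yl)cyclopent-1-ene-1-carbaldehyde
Product: 7 [(5R)-2-methyl-5-(propan-2-yl)cyclopent-1-en-1-yl]methanol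
Conditions: NaBH4, CeCl3·7H2O, MeOH, 0 °C
Reagents that add atoms: none
Why: Luche reduction: the cerium-activated carbonyl takes hydride in the 1,2 mode only, giving the primary allylic alcohol without touching the tetrasubstituted alkene.

Step 5
Reactants: 7 [(5R)-2-methyl-5-(propan-2-yl)cyclopent-1-en-1-yl]methanol; 8 N,N-dimethylacetamide dimethyl acetal
Product: 10 2-[(1R,3R)-1-methyl-2-methylidene-3-(propan-2-yl)cyclopentyl]-N,N-dimethylacetamide, via ketene N,O-acetal 9 (not isolated)
Conditions: 8 (3 equiv), xylene, 140 °C, MeOH distilled off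
Reagents that add atoms: N,N-dimethylacetamide dimethyl acetal (8), CC(OC)(OC)N(C)C
Why: Eschenmoser–Claisen rearrangement: acetal exchange gives the ketene N,O-acetal, whose chair-like [3,3]-sigmatropic shift is expected to occur on the ring face opposite to the neighbouring isopropyl group, setting the quaternary carbon with the acetamide arm trans to isopropyl (1R) and unveiling an exocyclic methylene.

Step 6
Reactants: 10 2-[(1R,3R)-1-methyl-2-methylidene-3-(propan-2-yl)cyclopentyl]-N,N-dimethylacetamide
Product: 12 2-[(1R,3R)-1-methyl-2-oxo-3-(propan-2-yl)cyclopentyl]-N,N-dimethylacetamide, via spiro ozonide 11 (not isolated)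
Conditions: O3, CH2Cl2, −78 °C; then Me2S, −78 °C to rt
Reagents that add atoms: ozone, [O-][O+]=O
Why: Ozonolysis of the only alkene excises the exocyclic carbon as formaldehyde and gives the cyclopentanone; the neutral reductive work-up is chosen so that the now enolisable isopropyl-bearing carbon does not epimerise, and the tertiary amide is inert to ozone.

Step 7
Reactants: 12 2-[(1R,3R)-1-methyl-2-oxo-3-(propan-2-yl)cyclopentyl]-N,N-dimethylacetamide; 13 allylmagnesium bromide
Product: 14 2-[(1R,2S,3R)-2-hydroxy-1-methyl-3-(propan-2-yl)-2-(prop-2-en-1-yl)cyclopentyl]-N,N-dimethylacetamide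
Conditions: 13 (1.3 equiv), THF, −78 °C; then H2O
Reagents that add atoms: allylmagnesium bromide (13), C=CC[Mg]Br
Why: Grignard 1,2-addition, much faster at the ketone than at the tertiary amide at −78 °C, is expected from the face opposite to the adjacent isopropyl group (the face that carries the amide arm, whose carbonyl can hold the magnesium), which sets the carbinol carbon (2S) with hydroxyl cis to isopropyl and methyl and the allyl group cis to the amide arm.

Step 8
Reactants: 14 2-[(1R,2S,3R)-2-hydroxy-1-methyl-3-(propan-2-yl)-2-(prop-2-en-1-yl)cyclopentyl]-N,N-dimethylacetamide; 15 2-bromopropene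
Product: 18 1-[(1R,2S,3R)-2-hydroxy-1-methyl-3-(propan-2-yl)-2-(prop-2-en-1-yl)cyclopentyl]-3-methylbut-3-en-2-one, via isopropenyllithium 16 (not isolated), via dilithium hemiaminalate 17 (not isolated)
Conditions: 15 (3 equiv), tert-butyllithium (2 equiv per 15), Et2O, −78 °C; then 14, THF, −78 to 0 °C; then H2O
Reagents that add atoms: 2-bromopropene (15), CC(Br)=C, delivered as isopropenyllithium (16), [Li]C(C)=C
Why: Acyl substitution of a tertiary amide by a vinyllithium: after deprotonation of the tertiary alcohol, isopropenyllithium adds once to give a tetrahedral lithium hemiaminalate that is stable until aqueous work-up, so the enone appears only after the organolithium is quenched and no stereocentre is affected.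

Step 9
Reactants: 18 1-[(1R,2S,3R)-2-hydroxy-1-methyl-3-(propan-2-yl)-2-(prop-2-en-1-yl)cyclopentyl]-3-methylbut-3-en-2-one
Product: 19 (3R,3aS,8aR)-3a-hydroxy-6,8a-dimethyl-3-(propan-2-yl)-2,3,3a,4,8,8a-hexahydroazulen-7(1H)-one
Conditions: second-generation Grubbs catalyst RuCl2(H2IMes)(PCy3)(=CHPh) (5–10 mol %), toluene (5 mM), 80 °C, argon sparge
Reagents that add atoms: none
Why: Ring-closing olefin metathesis: the ruthenium benzylidene initiates at the monosubstituted allyl terminus on C3a, the new alkylidene adds to the isopropenyl ketone through a ruthenacyclobutane, and cycloreversion releases ethene and the C5=C6 bond. The closest known reaction type is ring-closing metathesis of an ω-alkenyl α-methylene ketone to a 2-methylcycloalk-2-enone. The seven-membered ring is closed with both former alkene carbons (C5 and C6) as ring members, giving a cis-fused bicyclo[5.3.0]decenone. No stereocentre is created: the three cyclopentane centres are carried through and the ring alkene can only be Z. The step needs ring closure to beat homodimerisation at the allyl group; the two arms sit cis on the adjacent carbons C3a and C8a, the electron-poor 1,1-disubstituted enone alkene does not dimerise, and high dilution with removal of ethene drives the closure.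

Step 10
Reactants: 19 (3R,3aS,8aR)-3a-hydroxy-6,8a-dimethyl-3-(propan-2-yl)-2,3,3a,4,8,8a-hexahydroazulen-7(1H)-one
Product: 20 (3R,3aS,7R,8aR)-6,8a-dimethyl-3-(propan-2-yl)-1,2,3,7,8,8a-hexahydroazulene-3a,7(4H)-diol
Conditions: (S)-1-methyl-3,3-diphenyltetrahydro-1H,3H-pyrrolo[1,2-c][1,3,2]oxazaborole [(S)-Me-CBS] (0.2 equiv), catecholborane (2.5 equiv), toluene, −78 °C; then MeOH, aq. NaOH
Reagents that add atoms: none
Why: Corey–Bakshi–Shibata reduction: the (S)-oxazaborolidine binds the carbonyl with the α-methylalkenyl branch as the large group and catecholborane delivers hydride in the 1,2 mode to the face that gives the (7R) alcohol, an approach anti to the angular C8a methyl that the substrate should also favour.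

Step 11
Reactants: 20 (3R,3aS,7R,8aR)-6,8a-dimethyl-3-(propan-2-yl)-1,2,3,7,8,8a-hexahydroazulene-3a,7(4H)-diol; 21 4-methoxybenzoyl chloride
Product: 22 (3R,3aS,7R,8aR)-3a-hydroxy-6,8a-dimethyl-3-(propan-2-yl)-1,2,3,3a,4,7,8,8a-octahydroazulen-7-yl 4-methoxybenzoate
Conditions: 21 (1.2 equiv), Et3N, DMAP (cat.), CH2Cl2, 0 °C to rt
Reagents that add atoms: 4-methoxybenzoyl chloride (21), COc1ccc(cc1)C(Cl)=O
Why: Nucleophilic-catalysis acylation (DMAP) is selective for the secondary allylic C7 hydroxyl because the C3a hydroxyl is tertiary and flanked by two substituted carbons, and the configuration at C7 is retained.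

Step 12
Reactants: 22 (3R,3aS,7R,8aR)-3a-hydroxy-6,8a-dimethyl-3-(propan-2-yl)-1,2,3,3a,4,7,8,8a-octahydroazulen-7-yl 4-methoxybenzoate
Product: 24 (3R,3aS,6R,7R,8aR)-3a,6-dihydroxy-6,8a-dimethyl-3-(propan-2-yl)decahydroazulen-7-yl 4-methoxybenzoate (CNP0244624.1), via tertiary hydroperoxide 23 (not isolated)
Conditions: Mn(dpm)3 (dpm = 2,2,6,6-tetramethylheptane-3,5-dionate; 10 mol %), PhSiH3 (2 equiv), O2 (1 atm), i-PrOH/CH2Cl2, 0 °C to rt; then PPh3
Reagents that add atoms: dioxygen, O=O
Why: Mukaiyama-type hydration by metal-hydride hydrogen atom transfer: H• adds to C5 to give the tertiary C6 radical (Markovnikov sense), O2 is expected to capture it on the face opposite to the vicinal C7 ester (the ester face also carries the C3a hydroxyl and C8a methyl and is the shielded one), and PPh3 reduces the hydroperoxide, giving the trans 6,7-diol monoester (6R) under conditions that avoid the transannular ether a cationic hydration would form with the C3a hydroxyl.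

Compound list
1 | (S)-(−)-limonene, (4S)-1-methyl-4-(prop-1-en-2-yl)cyclohex-1-ene | CC1=CC[C@@H](C(C)=C)CC1 | starting material
2 | (4S)-1-methyl-4-(propan-2-yl)cyclohex-1-ene | CC1=CC[C@@H](C(C)C)CC1 | intermediate
3 | (4S)-1-methyl-4-(propan-2-yl)-7,8,9-trioxabicyclo[4.2.1]nonane, ozonide of 2, not isolated, bridgehead centres unspecified | CC12CC[C@H](C(C)C)CC(OO1)O2 | intermediate
4 | (3S)-6-oxo-3-(propan-2-yl)heptanal | O=CC[C@@H](C(C)C)CCC(C)=O | intermediate
5 | (5R)-2-hydroxy-2-methyl-5-(propan-2-yl)cyclopentane-1-carbaldehyde, aldol adduct, not isolated, C1 and C2 unspecified | O=CC1C(C)(O)CC[C@@H]1C(C)C | intermediate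
6 | (5R)-2-methyl-5-(propan-2-yl)cyclopent-1-ene-1-carbaldehyde | O=CC1=C(C)CC[C@@H]1C(C)C | intermediate
7 | [(5R)-2-methyl-5-(propan-2-yl)cyclopent-1-en-1-yl]methanol | OCC1=C(C)CC[C@@H]1C(C)C | intermediate
8 | N,N-dimethylacetamide dimethyl acetal (1,1-dimethoxy-N,N-dimethylethanamine) | CC(OC)(OC)N(C)C | starting material
9 | 1-{[(5R)-2-methyl-5-(propan-2-yl)cyclopent-1-en-1-yl]methoxy}-N,N-dimethylethen-1-amine, ketene N,O-acetal, not isolated | C=C(N(C)C)OCC1=C(C)CC[C@@H]1C(C)C | intermediate
10 | 2-[(1R,3R)-1-methyl-2-methylidene-3-(propan-2-yl)cyclopentyl]-N,N-dimethylacetamide | CN(C)C(=O)C[C@@]1(C)CC[C@H](C(C)C)C1=C | intermediate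
11 | 2-[(6R,9R)-6-methyl-9-(propan-2-yl)-1,2,4-trioxaspiro[4.4]nonan-6-yl]-N,N-dimethylacetamide, spiro ozonide of 10, not isolated, spiro centre unspecified | CN(C)C(=O)C[C@@]1(C)CC[C@H](C(C)C)C12OCOO2 | intermediate
12 | 2-[(1R,3R)-1-methyl-2-oxo-3-(propan-2-yl)cyclopentyl]-N,N-dimethylacetamide | CN(C)C(=O)C[C@@]1(C)CC[C@H](C(C)C)C1=O | intermediate
13 | allylmagnesium bromide | C=CC[Mg]Br | starting material
14 | 2-[(1R,2S,3R)-2-hydroxy-1-methyl-3-(propan-2-yl)-2-(prop-2-en-1-yl)cyclopentyl]-N,N-dimethylacetamide | CN(C)C(=O)C[C@@]1(C)CC[C@H](C(C)C)[C@@]1(O)CC=C | intermediate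
15 | 2-bromopropene | CC(Br)=C | starting material
16 | isopropenyllithium (prop-1-en-2-yllithium), made in the flask, not isolated | [Li]C(C)=C | intermediate
17 | dilithium salt of the tetrahedral adduct of 14 with isopropenyllithium (lithium hemiaminalate), not isolated, new centre unspecified | C=C(C)C(O[Li])(N(C)C)C[C@@]1(C)CC[C@H](C(C)C)[C@@]1(O[Li])CC=C | intermediate
18 | 1-[(1R,2S,3R)-2-hydroxy-1-methyl-3-(propan-2-yl)-2-(prop-2-en-1-yl)cyclopentyl]-3-methylbut-3-en-2-one | C=C(C)C(=O)C[C@@]1(C)CC[C@H](C(C)C)[C@@]1(O)CC=C | intermediate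
19 | (3R,3aS,8aR)-3a-hydroxy-6,8a-dimethyl-3-(propan-2-yl)-2,3,3a,4,8,8a-hexahydroazulen-7(1H)-one | O=C1C[C@@]2(C)CC[C@H](C(C)C)[C@@]2(O)CC=C1C | intermediate
20 | (3R,3aS,7R,8aR)-6,8a-dimethyl-3-(propan-2-yl)-1,2,3,7,8,8a-hexahydroazulene-3a,7(4H)-diol | O[C@@H]1C[C@@]2(C)CC[C@H](C(C)C)[C@@]2(O)CC=C1C | intermediate
21 | 4-methoxybenzoyl chloride | COc1ccc(cc1)C(Cl)=O | starting material
22 | (3R,3aS,7R,8aR)-3a-hydroxy-6,8a-dimethyl-3-(propan-2-yl)-1,2,3,3a,4,7,8,8a-octahydroazulen-7-yl 4-methoxybenzoate | COc1ccc(cc1)C(=O)O[C@@H]1C[C@@]2(C)CC[C@H](C(C)C)[C@@]2(O)CC=C1C | intermediate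
23 | (3R,3aS,6R,7R,8aR)-6-hydroperoxy-3a-hydroxy-6,8a-dimethyl-3-(propan-2-yl)decahydroazulen-7-yl 4-methoxybenzoate, not isolated | COc1ccc(cc1)C(=O)O[C@@H]1C[C@@]2(C)CC[C@H](C(C)C)[C@@]2(O)CC[C@@]1(C)OO | intermediate
24 | (3R,3aS,6R,7R,8aR)-3a,6-dihydroxy-6,8a-dimethyl-3-(propan-2-yl)decahydroazulen-7-yl 4-methoxybenzoate (CNP0244624.1) | COc1ccc(C(=O)O[C@@H]2C[C@@]3(C)CC[C@H](C(C)C)[C@@]3(O)CC[C@@]2(C)O)cc1 | target

Total step count: 12. Longest linear sequence: 12 steps (1 to 24); all other starting materials (8, 13, 15, 21) are used as purchased.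

Steps most likely to fail

Step 12 is the most exposed. Capture of the planar C6 radical by O2 may show poor facial discrimination, or the radical may simply be reduced to the alkane.

Step 9, the key ring closure, is next. The electron-poor, 1,1-disubstituted isopropenyl ketone may engage the ruthenium alkylidene too slowly, so that oligomerisation through the allyl group takes over. The fallback changes the oxidation level at which the same C5=C6 bond is closed and sets out from 18. Reduction with the (S)-oxazaborolidine/catecholborane system of step 10 should give (2R)-1-[(1R,2S,3R)-2-hydroxy-1-methyl-3-(propan-2-yl)-2-(prop-2-en-1-yl)cyclopentyl]-3-methylbut-3-en-2-ol F1. Acylation with 21 would give (2R)-1-[(1R,2S,3R)-2-hydroxy-1-methyl-3-(propan-2-yl)-2-(prop-2-en-1-yl)cyclopentyl]-3-methylbut-3-en-2-yl 4-methoxybenzoate F2. Ring-closing metathesis of this electron-richer 2-methylallyl ester with the same catalyst would come back to the route at 22.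

Step 10 is third. Hydride delivery may lose facial selectivity if the catalyst and the folded bicyclic substrate turn out to be mismatched. The fallback is stereoconvergent and sets out from 19. Luche reduction (NaBH4, CeCl3·7H2O, MeOH) would give a separable mixture of 20 and its epimer (3R,3aS,7S,8aR)-6,8a-dimethyl-3-(propan-2-yl)-1,2,3,7,8,8a-hexahydroazulene-3a,7(4H)-diol F3. Alcohol 20 is acylated as in step 11. F3 is esterified with 4-methoxybenzoic acid under Mitsunobu conditions (PPh3, diisopropyl azodicarboxylate, THF) with inversion at C7, so that both epimers come back to the route at 22.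

Further compounds
F1 | step 9 | (2R)-1-[(1R,2S,3R)-2-hydroxy-1-methyl-3-(propan-2-yl)-2-(prop-2-en-1-yl)cyclopentyl]-3-methylbut-3-en-2-ol | C=C(C)[C@H](O)C[C@@]1(C)CC[C@H](C(C)C)[C@@]1(O)CC=C
F2 | step 9 | (2R)-1-[(1R,2S,3R)-2-hydroxy-1-methyl-3-(propan-2-yl)-2-(prop-2-en-1-yl)cyclopentyl]-3-methylbut-3-en-2-yl 4-methoxybenzoate | COc1ccc(cc1)C(=O)O[C@@H](C(C)=C)C[C@@]1(C)CC[C@H](C(C)C)[C@@]1(O)CC=C
F3 | step 10 | (3R,3aS,7S,8aR)-6,8a-dimethyl-3-(propan-2-yl)-1,2,3,7,8,8a-hexahydroazulene-3a,7(4H)-diol | O[C@H]1C[C@@]2(C)CC[C@H](C(C)C)[C@@]2(O)CC=C1C
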